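The synthesis rests on cutting the bond between lactone C3 and its vanillyl CH2 and making it by benzylation of an enolate that is born in the same flask. The key step exploits the trans-vicinal C3/C4 pair of the γ-butyrolactone ring (O1, C2, C3, C4, C5), which maps onto Cα/Cβ of a butenolide. A lithiated veratraldehyde dithiane adds to C4 of (5R)-5-(menthyloxy)furan-2(5H)-one, and the C2–C3 lithium enolate is trapped by 4-(benzyloxy)-3-methoxybenzyl bromide. One operation thus forms two C–C bonds and both ring stereocentres, relayed from the removable C5 acetal. Acetal reduction, dithiane hydrolysis, debenzylation and Felkin-controlled ketone reduction finish the route.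

Key step: step 3

Assumption: the lactone is numbered O1, C2 (C=O), C3, C4, C5 throughout, and (5R)-5-(l-menthyloxy)furan-2(5H)-one and 4-(benzyloxy)-3-methoxybenzyl alcohol are taken as purchasable.

Step 1
Reactants: 1 3,4-dimethoxybenzaldehyde; 2 propane-1,3-dithiol
Product: 3 2-(3,4-dimethoxyphenyl)-1,3-dithiane
Conditions: BF3·OEt2 (cat.), CH2Cl2, 0 °C to rt
Reagents that add atoms: none
Why: Lewis-acid-catalysed dithioacetalisation of an aryl aldehyde should proceed cleanly and turns the future carbinol carbon into a Corey–Seebach acyl-anion equivalent; no stereocentre is formed.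

Step 2
Reactants: 4 4-(benzyloxy)-3-methoxybenzyl alcohol
Product: 5 4-(benzyloxy)-3-methoxybenzyl bromide
Conditions: PBr3, Et2O, 0 °C
Reagents that add atoms: phosphorus tribromide, BrP(Br)Br
Why: Conversion of a primary benzylic alcohol into the bromide through its bromophosphite (SN2 displacement) is routine, and the benzyl aryl ether should survive the cold, short exposure.

Step 3
Reactants: 3 2-(3,4-dimethoxyphenyl)-1,3-dithiane; 6 (5R)-5-(l-menthyloxy)furan-2(5H)-one; 5 4-(benzyloxy)-3-methoxybenzyl bromide
Product: 9 (3R,4R,5R)-3-[4-(benzyloxy)-3-methoxybenzyl]-4-[2-(3,4-dimethoxyphenyl)-1,3-dithian-2-yl]-5-(l-menthyloxy)dihydrofuran-2(3H)-one, via lithiated dithiane 7 (not isolated), via lithium lactone enolate 8 (not isolated)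
Conditions: n-BuLi, THF, −78 to −20 °C; 6, −78 °C; then 5, DMPU, −78 °C to rt
Reagents that add atoms: none
Why: Deprotonation of 3 gives the sulfur-stabilised carbanion 7, which adds in a 1,4-sense to C4 of butenolide 6; the lithium enolate 8 formed at C2–C3 is then C-alkylated by bromide 5 in an SN2 step that makes the C3–CH2Ar bond. The closest known reaction type is the tandem conjugate addition–enolate alkylation of 5-alkoxybutenolides with Corey–Seebach dithiane anions. No ring is closed in this step. C4 is set by the C5 acetal centre, because the bulky nucleophile should approach the face anti to the menthyloxy group, and C3 is set by C4, because the benzyl bromide should approach anti to the quaternary dithianyl substituent, which gives the all-trans 3,4,5 array with 3R,4R. The step needs 1,4- over 1,2-addition, which the soft and hindered 2-aryl dithiane anion secures, and C-mono-alkylation, which the reactive benzylic bromide in THF/DMPU and the crowded tertiary C3 of the product secure.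

Step 4
Reactants: 9 (3R,4R,5R)-3-[4-(benzyloxy)-3-methoxybenzyl]-4-[2-(3,4-dimethoxyphenyl)-1,3-dithian-2-yl]-5-(l-menthyloxy)dihydrofuran-2(3H)-one
Product: 12 (3R,4R)-3-[4-(benzyloxy)-3-methoxybenzyl]-4-[2-(3,4-dimethoxyphenyl)-1,3-dithian-2-yl]dihydrofuran-2(3H)-one, via potassium 4-oxobutanoate 10 (not isolated), via potassium 4-hydroxybutanoate 11 (not isolated)
Conditions: NaBH4, KOH, EtOH/H2O, rt; then aq. HCl (pH 2), rt
Reagents that add atoms: potassium hydroxide, [K+].[OH-] (oxygen of the carboxylate in 10 and 11, kept in part in the lactone C=O)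
Why: Saponification of the acylal opens the ring and expels menthol to give aldehyde 10, borohydride reduces it in situ to 11, and acidification relactonises through the new primary alcohol, so C5 becomes CH2. Both stereocentres should be retained because the aldehyde is reduced faster than its hindered α-carbon (C4) can enolise.

Step 5
Reactants: 12 (3R,4R)-3-[4-(benzyloxy)-3-methoxybenzyl]-4-[2-(3,4-dimethoxyphenyl)-1,3-dithian-2-yl]dihydrofuran-2(3H)-one
Product: 13 (3R,4R)-3-[4-(benzyloxy)-3-methoxybenzyl]-4-(3,4-dimethoxybenzoyl)dihydrofuran-2(3H)-one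
Conditions: HgO, BF3·OEt2, THF/H2O (85:15), rt
Reagents that add atoms: water, O
Why: Thiophilic Hg(II)-assisted hydrolysis of the dithioacetal (Corey–Seebach unmasking) should release the aryl ketone under conditions too weakly basic to epimerise C4 or eliminate the β-acyloxy group.

Step 6
Reactants: 13 (3R,4R)-3-[4-(benzyloxy)-3-methoxybenzyl]-4-(3,4-dimethoxybenzoyl)dihydrofuran-2(3H)-one
Product: 14 (3R,4R)-4-(3,4-dimethoxybenzoyl)-3-(4-hydroxy-3-methoxybenzyl)dihydrofuran-2(3H)-one
Conditions: H2 (1 atm), 10% Pd/C, EtOAc, rt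
Reagents that add atoms: none
Why: Hydrogenolysis of the benzyl aryl ether should be much faster than reduction of the electron-rich aryl ketone in neutral EtOAc. It is placed before the ketone reduction so that the later electron-rich benzylic alcohol is never exposed to Pd/H2.

Step 7
Reactants: 14 (3R,4R)-4-(3,4-dimethoxybenzoyl)-3-(4-hydroxy-3-methoxybenzyl)dihydrofuran-2(3H)-one
Product: 15 (3R,4R)-4-[(S)-(3,4-dimethoxyphenyl)(hydroxy)methyl]-3-(4-hydroxy-3-methoxybenzyl)dihydrofuran-2(3H)-one
Conditions: L-Selectride (2.5 equiv), THF, −78 °C; AcOH, −78 °C to rt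
Reagents that add atoms: none
Why: Felkin–Anh-controlled addition of the bulky tri-sec-butylborohydride, with the benzyl-bearing ring carbon C3 as the large group anti to the incoming hydride, should give the (S)-carbinol. One equivalent of hydride is spent on the phenol, the lactone should not be reduced at −78 °C, and the cold acidic quench should prevent alkoxide-driven lactone migration.

Compound list
1 | 3,4-dimethoxybenzaldehyde (veratraldehyde) | COc1ccc(C=O)cc1OC | starting material
2 | propane-1,3-dithiol | SCCCS | starting material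
3 | 2-(3,4-dimethoxyphenyl)-1,3-dithiane | COc1ccc(C2SCCCS2)cc1OC | intermediate
4 | 4-(benzyloxy)-3-methoxybenzyl alcohol | COc1cc(CO)ccc1OCc1ccccc1 | starting material
5 | 4-(benzyloxy)-3-methoxybenzyl bromide | COc1cc(CBr)ccc1OCc1ccccc1 | intermediate
6 | (5R)-5-{[(1R,2S,5R)-2-isopropyl-5-methylcyclohexyl]oxy}furan-2(5H)-one [(5R)-5-(l-menthyloxy)furan-2(5H)-one] | O=C1C=C[C@H](O[C@@H]2C[C@H](C)CC[C@H]2C(C)C)O1 | starting material
7 | 2-(3,4-dimethoxyphenyl)-2-lithio-1,3-dithiane | [Li]C1(c2ccc(OC)c(OC)c2)SCCCS1 | intermediate (not isolated)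
8 | lithium (4R,5R)-4-[2-(3,4-dimethoxyphenyl)-1,3-dithian-2-yl]-5-(l-menthyloxy)-4,5-dihydrofuran-2-olate | [Li+].C1=C([O-])O[C@@H](O[C@@H]2C[C@H](C)CC[C@H]2C(C)C)[C@@H]1C1(c2ccc(OC)c(OC)c2)SCCCS1 | intermediate (not isolated)
9 | (3R,4R,5R)-3-[4-(benzyloxy)-3-methoxybenzyl]-4-[2-(3,4-dimethoxyphenyl)-1,3-dithian-2-yl]-5-(l-menthyloxy)dihydrofuran-2(3H)-one | COc1cc(C[C@H]2C(=O)O[C@@H](O[C@@H]3C[C@H](C)CC[C@H]3C(C)C)[C@@H]2C2(c3ccc(OC)c(OC)c3)SCCCS2)ccc1OCc1ccccc1 | intermediate
10 | potassium (2R,3R)-2-[4-(benzyloxy)-3-methoxybenzyl]-3-[2-(3,4-dimethoxyphenyl)-1,3-dithian-2-yl]-4-oxobutanoate | COc1cc(C[C@@H](C(=O)[O-])[C@H](C=O)C2(c3ccc(OC)c(OC)c3)SCCCS2)ccc1OCc1ccccc1.[K+] | intermediate (not isolated)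
11 | potassium (2R,3R)-2-[4-(benzyloxy)-3-methoxybenzyl]-3-[2-(3,4-dimethoxyphenyl)-1,3-dithian-2-yl]-4-hydroxybutanoate | COc1cc(C[C@@H](C(=O)[O-])[C@H](CO)C2(c3ccc(OC)c(OC)c3)SCCCS2)ccc1OCc1ccccc1.[K+] | intermediate (not isolated)
12 | (3R,4R)-3-[4-(benzyloxy)-3-methoxybenzyl]-4-[2-(3,4-dimethoxyphenyl)-1,3-dithian-2-yl]dihydrofuran-2(3H)-one | COc1cc(C[C@H]2C(=O)OC[C@@H]2C2(c3ccc(OC)c(OC)c3)SCCCS2)ccc1OCc1ccccc1 | intermediate
13 | (3R,4R)-3-[4-(benzyloxy)-3-methoxybenzyl]-4-(3,4-dimethoxybenzoyl)dihydrofuran-2(3H)-one | COc1cc(C[C@H]2C(=O)OC[C@@H]2C(=O)c2ccc(OC)c(OC)c2)ccc1OCc1ccccc1 | intermediate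
14 | (3R,4R)-4-(3,4-dimethoxybenzoyl)-3-(4-hydroxy-3-methoxybenzyl)dihydrofuran-2(3H)-one | COc1cc(C[C@H]2C(=O)OC[C@@H]2C(=O)c2ccc(OC)c(OC)c2)ccc1O | intermediate
15 | (3R,4R)-4-[(S)-(3,4-dimethoxyphenyl)(hydroxy)methyl]-3-(4-hydroxy-3-methoxybenzyl)dihydrofuran-2(3H)-one | COc1cc(C[C@H]2C(=O)OC[C@@H]2[C@H](O)c2ccc(OC)c(OC)c2)ccc1O | target

Total step count: 7
Longest linear sequence: 6 (steps 1, 3, 4, 5, 6, 7)

Steps most likely to fail

Step 3. The C-benzylation of the hindered enolate 8, which sits next to the quaternary dithianyl carbon, may be outrun by proton transfer, so that the enolate is quenched unalkylated, or the three-component sequence may stall after the conjugate addition. The fallback sets out from 3 and 6 and comes back at 12. The conjugate addition is run alone and quenched with NH4Cl to isolate (4R,5R)-4-[2-(3,4-dimethoxyphenyl)-1,3-dithian-2-yl]-5-(l-menthyloxy)dihydrofuran-2(3H)-one F1. The acetal is then removed first (NaBH4, KOH, EtOH/H2O; then HCl) to give (R)-4-[2-(3,4-dimethoxyphenyl)-1,3-dithian-2-yl]dihydrofuran-2(3H)-one F2. The enolate of F2 (LDA, THF, −78 °C) is then alkylated with 5 in a separate step, anti to the C4 substituent, which should give 12. The bond is thus made by a stand-alone alkylation of the auxiliary-free β-substituted butyrolactone instead of inside the tandem sequence.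

Step 7. The hydride may attack the carbonyl with poor facial selectivity (erosion of Felkin control by the ring conformation), or the bulky basic hydride may enolise the ketone and epimerise C4 instead of reducing it. The fallback sets out from 14 and comes back at 15; it makes no new compound (F0). Substrate control is replaced by catalyst control: Corey–Bakshi–Shibata reduction with (R)-2-methyl-CBS-oxazaborolidine (cat.) and BH3·SMe2 in THF at −20 °C, with extra borane for the phenol. This should deliver hydride to the face that gives the (S)-aryl carbinol regardless of the bias of the neighbouring centre, under non-basic conditions.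

Step 4. After ring opening, the transient aldehyde may enolise under KOH before it is reduced, which would epimerise C4 and lead to the cis-lactone after ring closure. The fallback sets out from 9 and comes back at 12; it makes no new compound (F0). The acetal is reduced without opening the ring by ionic hydrogenation (Et3SiH, BF3·OEt2, CH2Cl2, −78 to 0 °C): loss of menthol gives the cyclic acyloxocarbenium ion at C5, which is trapped by hydride, so no enolisable aldehyde is ever formed.

Further compounds
F1 | step 3 | (4R,5R)-4-[2-(3,4-dimethoxyphenyl)-1,3-dithian-2-yl]-5-(l-menthyloxy)dihydrofuran-2(3H)-one | C1C(=O)O[C@@H](O[C@@H]2C[C@H](C)CC[C@H]2C(C)C)[C@@H]1C1(c2ccc(OC)c(OC)c2)SCCCS1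
F2 | step 3 | (R)-4-[2-(3,4-dimethoxyphenyl)-1,3-dithian-2-yl]dihydrofuran-2(3H)-one | C1C(=O)OC[C@@H]1C1(c2ccc(OC)c(OC)c2)SCCCS1
F0 | step 7 | none | none
F0 | step 4 | none | none
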